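## Retrosynthetic overview

- The last step only removes three silyl ethers from the fully assembled (2S)-flavanone; nothing else changes after the key step.
- Ring C is opened at C3–C4 and O1–C2 into a ring-A salicylaldehyde (formyl carbon = C4, free ortho hydroxyl = O1, side chain already at the future C8) and a ring-B aryl acetylene (alkyne carbons = C2 and C3, chromene already in place). In the forward direction, rhodium-catalysed alkyne hydroacylation followed in the same flask by a catalyst-controlled oxa-Michael closure builds ring C and sets C2.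
- Enabling feature: the ortho-acylphenol array O1–C8a–C4a–C4 shared by rings A and C. At the aldehyde oxidation level it chelates rhodium for formyl C–H activation, and the same oxygen, the only free phenol of ring A, then closes ring C, so the alkyl chain must end at C8.
- Fragment A: 2,4,6-trihydroxybenzaldehyde, bis-silylation, iodination ortho to the free phenol, Heck coupling with 2-methylbut-3-en-2-ol, hydrogenation.
- Fragment B: 4-bromoresorcinol is annulated with 3-methylbut-2-enoic acid (pyran ring first, bromine fixing the linear pattern), then reduction/dehydration, silylation and Sonogashira ethynylation. Ring order: pyran ring of fragment B, then ring C.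

Key step: step 10

Assumption: the facial sense of the cinchona thiourea on the chalcone intermediate of the key step cannot be assigned in advance; the quinidine-derived catalyst is written, and its quinine-derived pseudoenantiomer takes its place if a test closure gives the 2R ketone.

## Route

Step 1
Reactants: 1 2,4,6-trihydroxybenzaldehyde
Product: 2 2-hydroxy-4,6-bis(tert-butyldimethylsilyloxy)benzaldehyde
Conditions: TBSCl (2.1 equiv), imidazole (2.5 equiv), CH2Cl2–DMF, 0 °C
Reagents that add atoms: tert-butyldimethylsilyl chloride, CC(C)(C)[Si](C)(C)Cl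
Why: Silyl ether formation should take the para hydroxyl and one of the two equivalent ortho hydroxyls, while the last hydroxyl is held in the hydrogen bond to the formyl group and stays free.

Step 2
Reactants: 2 2-hydroxy-4,6-bis(tert-butyldimethylsilyloxy)benzaldehyde
Product: 3 2-hydroxy-3-iodo-4,6-bis(tert-butyldimethylsilyloxy)benzaldehyde
Conditions: NIS (1.05 equiv), CH2Cl2, 0 °C to rt
Reagents that add atoms: N-iodosuccinimide, O=C1CCC(=O)N1I
Why: Electrophilic aromatic iodination should go ortho to the free chelated phenol, because the only other open position lies between two bulky silyloxy groups.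

Step 3
Reactants: 3 2-hydroxy-3-iodo-4,6-bis(tert-butyldimethylsilyloxy)benzaldehyde; 4 2-methylbut-3-en-2-ol
Product: 5 (E)-2-hydroxy-3-(3-hydroxy-3-methylbut-1-en-1-yl)-4,6-bis(tert-butyldimethylsilyloxy)benzaldehyde
Conditions: Pd(OAc)2 (5 mol %), P(o-tol)3 (10 mol %), Et3N, MeCN, 80 °C
Reagents that add atoms: none
Why: In this Heck reaction the arylpalladium adds to the terminal alkene carbon, and β-hydride elimination can only give the (E)-styrenyl tertiary allylic alcohol because the carbinol carbon carries no hydrogen.

Step 4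
Reactants: 5 (E)-2-hydroxy-3-(3-hydroxy-3-methylbut-1-en-1-yl)-4,6-bis(tert-butyldimethylsilyloxy)benzaldehyde
Product: 6 2-hydroxy-3-(3-hydroxy-3-methylbutyl)-4,6-bis(tert-butyldimethylsilyloxy)benzaldehyde (fragment A)
Conditions: H2 (1 atm), Pd/C, Ph2S (cat.), EtOAc, rt
Reagents that add atoms: none
Why: Heterogeneous hydrogenation over the sulfide-moderated catalyst should saturate the disubstituted alkene and spare the aryl aldehyde, the tertiary alcohol and the silyl ethers.

Step 5
Reactants: 7 4-bromobenzene-1,3-diol (4-bromoresorcinol); 8 3-methylbut-2-enoic acid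
Product: 9 6-bromo-7-hydroxy-2,2-dimethylchroman-4-one
Conditions: P2O5 in MeSO3H (1:10 w/w, as solvent), 70 °C
Reagents that add atoms: none
Why: Friedel–Crafts acylation at the one open position that is ortho to one hydroxyl and para to the other, followed by oxa-Michael closure of the ortho hydroxyl onto the enone, should give the chromanone with the bromine fixing the linear substitution pattern.

Step 6
Reactants: 9 6-bromo-7-hydroxy-2,2-dimethylchroman-4-one
Product: 11 6-bromo-2,2-dimethyl-2H-chromen-7-ol, via 6-bromo-2,2-dimethylchromane-4,7-diol 10 (not isolated)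
Conditions: NaBH4, THF–EtOH, 0 °C to rt; then 2 M aq. HCl, 45 °C
Reagents that add atoms: none
Why: Hydride reduction of the ketone is followed by acid-promoted dehydration of the benzylic carbinol, which ionises easily because the cation is stabilised by the para hydroxyl and the ortho ring oxygen.

Step 7
Reactants: 11 6-bromo-2,2-dimethyl-2H-chromen-7-ol
Product: 12 (6-bromo-2,2-dimethyl-2H-chromen-7-yl)oxy-triisopropylsilane
Conditions: TIPSCl, imidazole, DMF, rt
Reagents that add atoms: triisopropylsilyl chloride, CC(C)[Si](Cl)(C(C)C)C(C)C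
Why: Silylation masks the phenol that would otherwise add to the ortho alkyne, and the triisopropylsilyl ether should withstand the later carbonate methanolysis.

Step 8
Reactants: 12 (6-bromo-2,2-dimethyl-2H-chromen-7-yl)oxy-triisopropylsilane; 13 ethynyltrimethylsilane
Product: 14 [2,2-dimethyl-6-(trimethylsilylethynyl)-2H-chromen-7-yl]oxy-triisopropylsilane
Conditions: Pd(PhCN)2Cl2 (3 mol %), P(t-Bu)3·HBF4 (6 mol %), CuI (copper iodide, 2 mol %), i-Pr2NH, dioxane, rt to 50 °C
Reagents that add atoms: none
Why: In this Sonogashira coupling the bulky electron-rich phosphine should allow oxidative addition into the electron-rich aryl bromide at low temperature, and the hindered chromene alkene does not take part.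

Step 9
Reactants: 14 [2,2-dimethyl-6-(trimethylsilylethynyl)-2H-chromen-7-yl]oxy-triisopropylsilane
Product: 15 (6-ethynyl-2,2-dimethyl-2H-chromen-7-yl)oxy-triisopropylsilane (fragment B)
Conditions: K2CO3 (0.2 equiv), MeOH–THF, 0 °C
Reagents that add atoms: none
Why: Methanolysis of the alkynyl C–Si bond under catalytic carbonate should be much faster than cleavage of the hindered aryl triisopropylsilyl ether.

Step 10
Reactants: 6 2-hydroxy-3-(3-hydroxy-3-methylbutyl)-4,6-bis(tert-butyldimethylsilyloxy)benzaldehyde (fragment A); 15 (6-ethynyl-2,2-dimethyl-2H-chromen-7-yl)oxy-triisopropylsilane (fragment B)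
Product: 17 (2S)-5,7-bis(tert-butyldimethylsilyloxy)-8-(3-hydroxy-3-methylbutyl)-2-[2,2-dimethyl-7-(triisopropylsilyloxy)-2H-chromen-6-yl]chroman-4-one, via (E)-2'-hydroxychalcone 16 (not isolated)
Conditions: [Rh(cod)OMe]2 (2.5 mol %), dppf (5.5 mol %), toluene, 70 °C; then 0 °C, quinidine-derived thiourea (10 mol %; from 9-amino-9-deoxy-epi-quinidine and 3,5-bis(trifluoromethyl)phenyl isothiocyanate), toluene, 0 °C
Reagents that add atoms: none
Why: Proposed new method: the formyl C–H bond of 6 adds oxidatively to the monovalent rhodium phenoxide formed from the free ortho hydroxyl (the O,acyl chelate suppresses decarbonylation), syn-hydrometalation of alkyne 15 places rhodium on the terminal carbon away from the ortho-silyloxy aryl group, and C–C reductive elimination gives the (E)-2'-hydroxychalcone 16 (C3–C4 bond); the bifunctional amine–thiourea then deprotonates the 2'-hydroxyl while binding the carbonyl oxygen and delivers the phenoxide to the β-carbon (O1–C2 bond). The closest known reaction type is the rhodium-catalysed hydroacylation of alkynes by salicylaldehydes followed by oxa-Michael closure to racemic chroman-4-ones, together with cinchona-thiourea-catalysed oxa-Michael cyclisations of 2'-hydroxy enones; their use in one flask with enantiocontrol on a terminal aryl alkyne is without direct precedent. Ring C closes by a 6-endo-trig conjugate addition. The C2 stereocentre is set by the chiral catalyst, which exposes one face of the enone to the hydrogen-bonded phenoxide. The step needs anti-Markovnikov regioselectivity (terminal alkyne with a bulky ortho substituent), chemoselectivity for the alkyne over the hindered chromene alkene, closure through the one free phenol only (the other ortho oxygen is silylated, so the side chain ends at C8), and a slow uncatalysed closure (no external base in the rhodium stage, low temperature in the second stage).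

Step 11
Reactants: 17 (2S)-5,7-bis(tert-butyldimethylsilyloxy)-8-(3-hydroxy-3-methylbutyl)-2-[2,2-dimethyl-7-(triisopropylsilyloxy)-2H-chromen-6-yl]chroman-4-one
Product: 18 (2S)-5,7-dihydroxy-2-(7-hydroxy-2,2-dimethyl-2H-chromen-6-yl)-8-(3-hydroxy-3-methylbutyl)chroman-4-one (CNP0423488.1)
Conditions: Bu4NF (4 equiv), AcOH (4 equiv), THF, 0 °C to rt
Reagents that add atoms: none
Why: Fluoride cleaves the three aryl silyl ethers, and the acetic acid buffer keeps the phenols protonated so that the retro-oxa-Michael ring opening that would racemise C2 should not set in and the tertiary alcohol and chromene are left alone.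

## Compound list

1 | 2,4,6-trihydroxybenzaldehyde | O=Cc1c(O)cc(O)cc1O | starting material
2 | 2-hydroxy-4,6-bis(tert-butyldimethylsilyloxy)benzaldehyde | O=Cc1c(O)cc(O[Si](C)(C)C(C)(C)C)cc1O[Si](C)(C)C(C)(C)C | intermediate
3 | 2-hydroxy-3-iodo-4,6-bis(tert-butyldimethylsilyloxy)benzaldehyde | O=Cc1c(O)c(I)c(O[Si](C)(C)C(C)(C)C)cc1O[Si](C)(C)C(C)(C)C | intermediate
4 | 2-methylbut-3-en-2-ol | C=CC(C)(C)O | starting material
5 | (E)-2-hydroxy-3-(3-hydroxy-3-methylbut-1-en-1-yl)-4,6-bis(tert-butyldimethylsilyloxy)benzaldehyde | O=Cc1c(O)c(/C=C/C(C)(C)O)c(O[Si](C)(C)C(C)(C)C)cc1O[Si](C)(C)C(C)(C)C | intermediate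
6 | 2-hydroxy-3-(3-hydroxy-3-methylbutyl)-4,6-bis(tert-butyldimethylsilyloxy)benzaldehyde | O=Cc1c(O)c(CCC(C)(C)O)c(O[Si](C)(C)C(C)(C)C)cc1O[Si](C)(C)C(C)(C)C | intermediate
7 | 4-bromobenzene-1,3-diol | Oc1ccc(Br)c(O)c1 | starting material
8 | 3-methylbut-2-enoic acid | CC(C)=CC(=O)O | starting material
9 | 6-bromo-7-hydroxy-2,2-dimethylchroman-4-one | CC1(C)CC(=O)c2cc(Br)c(O)cc2O1 | intermediate
10 | 6-bromo-2,2-dimethylchromane-4,7-diol (racemic, not isolated) | CC1(C)CC(O)c2cc(Br)c(O)cc2O1 | intermediate
11 | 6-bromo-2,2-dimethyl-2H-chromen-7-ol | CC1(C)C=Cc2cc(Br)c(O)cc2O1 | intermediate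
12 | (6-bromo-2,2-dimethyl-2H-chromen-7-yl)oxy-triisopropylsilane | CC1(C)C=Cc2cc(Br)c(O[Si](C(C)C)(C(C)C)C(C)C)cc2O1 | intermediate
13 | ethynyltrimethylsilane | C#C[Si](C)(C)C | starting material
14 | [2,2-dimethyl-6-(trimethylsilylethynyl)-2H-chromen-7-yl]oxy-triisopropylsilane | CC1(C)C=Cc2cc(C#C[Si](C)(C)C)c(O[Si](C(C)C)(C(C)C)C(C)C)cc2O1 | intermediate
15 | (6-ethynyl-2,2-dimethyl-2H-chromen-7-yl)oxy-triisopropylsilane | CC1(C)C=Cc2cc(C#C)c(O[Si](C(C)C)(C(C)C)C(C)C)cc2O1 | intermediate
16 | (E)-1-[2-hydroxy-3-(3-hydroxy-3-methylbutyl)-4,6-bis(tert-butyldimethylsilyloxy)phenyl]-3-[2,2-dimethyl-7-(triisopropylsilyloxy)-2H-chromen-6-yl]prop-2-en-1-one (not isolated) | O=C(/C=C/c1cc2C=CC(C)(C)Oc2cc1O[Si](C(C)C)(C(C)C)C(C)C)c1c(O)c(CCC(C)(C)O)c(O[Si](C)(C)C(C)(C)C)cc1O[Si](C)(C)C(C)(C)C | intermediate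
17 | (2S)-5,7-bis(tert-butyldimethylsilyloxy)-8-(3-hydroxy-3-methylbutyl)-2-[2,2-dimethyl-7-(triisopropylsilyloxy)-2H-chromen-6-yl]chroman-4-one | CC(C)(O)CCc1c(O[Si](C)(C)C(C)(C)C)cc(O[Si](C)(C)C(C)(C)C)c2c1O[C@H](c1cc3c(cc1O[Si](C(C)C)(C(C)C)C(C)C)OC(C)(C)C=C3)CC2=O | intermediate
18 | (2S)-5,7-dihydroxy-2-(7-hydroxy-2,2-dimethyl-2H-chromen-6-yl)-8-(3-hydroxy-3-methylbutyl)chroman-4-one | CC(C)(O)CCc1c(O)cc(O)c2c1O[C@H](c1cc3c(cc1O)OC(C)(C)C=C3)CC2=O | target

## Step count and risks

Total steps: 11. Longest linear sequence: 7 steps (steps 5 to 11).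

**Step 10 (proposed new method).** Facial control may be lost through a background ring closure mediated by residual rhodium phenoxide or through reversible retro-oxa-Michael opening under the amine catalyst. Markovnikov hydrometalation may also divert part of the alkyne to the branched enone. The fallback sets out from 6 and 15 and runs the two events as separate known reactions under achiral conditions. Hydroacylation with [RhCl(cod)]2, dppf and Na2CO3 in toluene at 80 °C gives chalcone 16, which is isolated and freed from any branched isomer. Ring closure with DBU (10 mol %) in toluene at rt gives the racemic flavanone F1. Preparative HPLC of F1 on a polysaccharide chiral stationary phase delivers 17, where the route is rejoined, and the (2R)-enantiomer F2. F2 is returned to F1 by DBU-mediated ring opening and reclosure and is resolved again.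

**Step 3.** Oxidative addition and migratory insertion may be slow at the doubly ortho-substituted, phenoxide-bearing aryl iodide, with protodeiodination and loss of the activated silyl ethers under the hot amine conditions. The fallback sets out from 2 and 4 and replaces cross-coupling by a sigmatropic route. Alcohol 4 is converted (n-BuLi, Boc2O, THF) into tert-butyl 2-methylbut-3-en-2-yl carbonate F3. Zerovalent-palladium-catalysed O-allylation of 2 with F3 (Pd(PPh3)4, THF, 0 °C) gives the tertiary allyl ether 2-[(2-methylbut-3-en-2-yl)oxy]-4,6-bis(tert-butyldimethylsilyloxy)benzaldehyde F4. Aromatic Claisen rearrangement (toluene, 100 °C) moves the allyl unit with transposition to the only free ortho carbon and gives 2-hydroxy-3-(3-methylbut-2-en-1-yl)-4,6-bis(tert-butyldimethylsilyloxy)benzaldehyde F5. Mukaiyama hydration (Co(acac)2, PhSiH3, O2, THF, rt) of the prenyl group then gives 6, where the route is rejoined; steps 2 to 4 are bypassed.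

**Step 8.** Oxidative addition into the electron-rich ortho-silyloxy aryl bromide may be slow enough for copper-mediated alkyne homocoupling to overtake the cross-coupling. The fallback sets out from 12 and builds the alkyne by one-carbon homologation. Bromine–lithium exchange (t-BuLi, THF, −78 °C, short contact to avoid silyl migration) and a DMF quench give 2,2-dimethyl-7-(triisopropylsilyloxy)-2H-chromene-6-carbaldehyde F6. Colvin homologation with lithiated trimethylsilyldiazomethane (TMSCHN2, LDA, THF, −78 °C to rt) gives 15, where the route is rejoined; compound 14 is bypassed.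

Further compounds
F1 | step 10 | racemic 5,7-bis(tert-butyldimethylsilyloxy)-8-(3-hydroxy-3-methylbutyl)-2-[2,2-dimethyl-7-(triisopropylsilyloxy)-2H-chromen-6-yl]chroman-4-one | CC(C)(O)CCc1c(O[Si](C)(C)C(C)(C)C)cc(O[Si](C)(C)C(C)(C)C)c2c1OC(c1cc3c(cc1O[Si](C(C)C)(C(C)C)C(C)C)OC(C)(C)C=C3)CC2=O
F2 | step 10 | (2R)-5,7-bis(tert-butyldimethylsilyloxy)-8-(3-hydroxy-3-methylbutyl)-2-[2,2-dimethyl-7-(triisopropylsilyloxy)-2H-chromen-6-yl]chroman-4-one | CC(C)(O)CCc1c(O[Si](C)(C)C(C)(C)C)cc(O[Si](C)(C)C(C)(C)C)c2c1O[C@@H](c1cc3c(cc1O[Si](C(C)C)(C(C)C)C(C)C)OC(C)(C)C=C3)CC2=O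
F3 | step 3 | tert-butyl 2-methylbut-3-en-2-yl carbonate | C=CC(C)(C)OC(=O)OC(C)(C)C
F4 | step 3 | 2-[(2-methylbut-3-en-2-yl)oxy]-4,6-bis(tert-butyldimethylsilyloxy)benzaldehyde | O=Cc1c(OC(C)(C)C=C)cc(O[Si](C)(C)C(C)(C)C)cc1O[Si](C)(C)C(C)(C)C
F5 | step 3 | 2-hydroxy-3-(3-methylbut-2-en-1-yl)-4,6-bis(tert-butyldimethylsilyloxy)benzaldehyde | O=Cc1c(O)c(CC=C(C)C)c(O[Si](C)(C)C(C)(C)C)cc1O[Si](C)(C)C(C)(C)C
F6 | step 8 | 2,2-dimethyl-7-(triisopropylsilyloxy)-2H-chromene-6-carbaldehyde | CC1(C)C=Cc2cc(C=O)c(O[Si](C(C)C)(C(C)C)C(C)C)cc2O1
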